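Molarity, not per cent, is the unit to watch in this flask.

| flask | substrate | remark | time |
|---|---|---|---|
| west | 0.54 M | run made earlier |  |
| south-east | 1.2 M | run made earlier |  |
| flask | 0.80 M |  | 2.5 d |

| run | time / d | target / % | isomer of the product / % |
|---|---|---|---|
| west | 0.250 | 25.9 | 16.0 |
| west | 0.417 | 32.3 | 21.6 |
| west | 0.833 | 38.3 | 26.6 |
| west | 1.67 | 38.5 | 30.9 |
| west | 3.00 | 35.2 | 32.2 |
| south-east | 0.250 | 26.5 | 16.3 |
| south-east | 0.833 | 44.9 | 25.3 |
| south-east | 1.25 | 48.1 | 26.8 |
| south-east | 2.00 | 51.3 | 25.8 |
| south-east | 3.00 | 53.2 | 25.5 |

(standard deviation of a reading: 0.5 percentage points)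
- share of target in target plus isomer of the product at 12 min
- share of target in target plus isomer of the product at 2.5 d
- a reading or a percentage of target counts all its forms, free or not

The target in the west run peaks at a reading of 38.5% and then falls, while the target in the south-east run is still rising at its last reading. So I hold two amounts against each other. The first is the highest target concentration read in the west run:

38.5% × 0.54 M = 0.208 M

The second is the same peak percentage taken of this flask's charge:

38.5% × 0.80 M = 0.308 M

I call this second amount the peak demand. In this flask it stands at 1.48 times the west peak, so I expect this flask to reach target concentrations that the west run did not read, and I don't expect the west run's fall to be copied. I place the late share between the 52.2% read in the west run and the 67.6% read in the south-east run, both at 3.00 d. For the early share I have the first readings, 61.8% in the west run and 61.9% in the south-east run, both at 0.250 d, and I expect this flask to stand a little above them at 12 min.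

The forecast gives 63.5% at 12 min and 56% at 2.5 d, “with free target capped near 0.3 M”.

The flask gives 62.9% at 12 min and 61.5% at 2.5 d.

    substrate → decomposition product (k = 1.65 × 10⁻⁵ /h)
    substrate ⇌ third isomer (K = 1.20, k = 0.0216 /h)
    substrate ⇌ isomer of the product (K = 2.30, k = 0.0399 /h)
    substrate ⇌ target (K = 2.20, k = 0.0678 /h)
    crystals ⇌ target, rate k5*(cs5 - [target]) while solid is left; crystals form when [target] > cs5 (solubility = 0.210 M, k = 1.44 /h)

Crystals form when dissolved target stands above 0.21 M, and the peak demand of this flask is higher; at 2.50 d the flask holds 18.6% of its charge as crystals, counted in target. The neighbour flask charged with 0.48 M has a peak demand of 0.185 M, lower than the west peak. Its share at 2.50 d is 53.1%, and its crystals stand at 0%.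

Readings and results come from a simulation from invented constants; the scatter is artificial.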